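## Analysis of the target

The target (C26H36O4) is a 21-membered macrocycle. Two benzene rings are joined once through a diaryl ether oxygen and once through an unbranched chain of fourteen methylene groups, and the large ring runs through three atoms of each arene, the oxygen and the fourteen chain carbons. Ring A is a 5-alkylresorcinol, with the chain at C5, a free hydroxyl at C1 and the bridging oxygen at C3. Ring B, numbered from its chain carbon C1, is a hydroquinone with hydroxyls at C2 and C5 and the bridging oxygen at C3, so C1, C2 and C3 carry three contiguous substituents. There is no stereocentre, and with two meta-bridged rings on so long a tether no stable atropisomer is expected, so nothing has to be controlled in three dimensions. The sensitive part is the ring B hydroquinone, which air oxidises to the quinone, above all in base; all three phenols are also incompatible with the strong bases used to build the carbon chain, so they stay masked until late. The difficulty lies in closing a 21-membered ring against oligomerisation, in telling apart the two oxygens of ring A, and in joining a saturated chain with no functional handle to both arenes. The strategy rests on ring A: its pattern of O at C1, O at C3 and alkyl at C5 is that of a 3,5,7-trioxo ester folded by an aldol reaction between its C2 and C7. The six ring carbons are C2 to C7 of that chain, the fourteen-carbon bridge is the substituent of the C7 ketone, and the C1 ester, removed at the end, marks one ring A oxygen as para to it while it is present.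

## Retrosynthetic reasoning

26 from 25: the two O–methyl bonds on ring B are cut last. Methyl ethers are chosen because they survive amide bases, 110 °C, carbonate, copper and hot hydroxide, and a Lewis-acid demethylation leaves the diaryl ether alone. The air-sensitive hydroquinone therefore appears only in the final step.

25 from 23 through 24: the bond between ring A and its ester carbon is cut. The ester is the last trace of the polyketide chain, and saponification followed by protodecarboxylation of 24 removes it. Once it is gone the two oxygens of ring A are equivalent by symmetry, which matters for the step before.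

23 from 22: the macrocycle is opened at the bond between the bridging oxygen and C3 of ring B. A phenoxide and an aryl bromide are stable, mutually inert functions until copper is added, so the precursor can be dosed slowly; a carbon–carbon closure in the chain would need extra functional groups that then have to be removed. The forward reaction must make the phenol para to the ester attack the bromide intramolecularly. Should the other phenol react instead, the product converges on 25 after the ester is removed.

22 from 17 and 18: ring A is taken apart at the bond between the ester-bearing carbon and the chain-bearing carbon, that is C2–C7 of trioxo ester 20. The reactive chain is not handled free but stored as diketo-dioxinone 17, which releases ketene 19 on heating for capture by methanol 18. What is gained is a ring A that is born with the bridge attached and the oxygens in place, so no aryl–alkyl coupling is needed on this ring. The forward reaction has to follow the aldol mode and no other cyclisation mode.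

17 from 15 and 12: the bond between the terminal methylene of the masked triketide and the acyl carbon is cut. In the forward sense dianion 16 of keto-dioxinone 15 is C-acylated by imidazolide 12, which joins the ring B chain fragment and the three-ketide unit convergently.

15 from 13: the acetyl group is disconnected from the 6-methyl carbon of dioxinone 13, to be installed through dienolate 14.

12 from 11, 10, and then 8 and 2: the imidazolide comes from acid 11, and the saturated chain is traced back to alkene 10, which is cut at the benzylic double bond into ylide 9 (from phosphonium salt 8) and aldehyde 2. A Wittig reaction is used because the ring B bromide must survive, which rules out attaching the chain by cross-coupling at that ring. For the same reason the alkene is removed by a metal-free transfer hydrogenation and not by catalytic hydrogenation. The aldehyde carbon becomes the fourteenth methylene.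

8 from 7, 5, 4 and 3: the phosphonium salt comes from bromo acid 7, which is reached from the symmetrical diacid 3 by full reduction to diol 4, substitution of one hydroxyl (5) and reoxidation of the other through aldehyde 6.

2 from 1: the O–methyl bond of the central ring B oxygen is cut; the starting phenol 1 already carries the bromine, the formyl group and the second methoxy group in the required 1,2,3,5 arrangement.

## Alternatives that were turned down

Alternative 1: The bridge is cut at both benzylic positions after introducing two double bonds, and the diaryl ether is kept intact in an open-chain dialdehyde A2. In the forward key step the bis-ylide from the twelve-carbon bis-phosphonium salt A3 condenses with both formyl groups of A2 under high dilution, giving the Z,Z macrocyclic diene A1; hydrogenation and demethylation would finish the synthesis. In its favour, it is clearly shorter and more convergent than the chosen route, the diaryl ether is made intermolecularly where it is easy, and with no bromide present the alkenes can be hydrogenated conventionally. Against it, the second olefination is the macrocyclisation. A non-stabilised, moisture-sensitive ylide has to persist at high dilution until the tethered aldehyde reaches it, while head-to-tail addition to a second molecule and two-to-one combinations of A3 with A2 remain open, and nothing can be recovered once the ylide is quenched. A2 also needs a desymmetrised 3,5-dioxygenated benzaldehyde and an ether coupling between two electron-rich partners. On step count this alternative is stronger. The chosen route offers in its place a ring closure from a bench-stable phenol bromide that can be added slowly to a catalyst and recovered if unreacted, and a ring A whose oxygens are differentiated by construction.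

Alternative 2: Ring A itself is disconnected into a cyclobutenone (four carbons) and an alkyne (two carbons), the alkyne being an ethynyl ether on the ring B oxygen, so that arene and macrocycle form together. In the forward key step, heating A5 opens the cyclobutenone to a vinylketene, which adds [2+2] to the tethered ynol ether; ring opening, 6π electrocyclisation and tautomerisation then give A4, the same structure as 25. In its favour, one reagent-free thermal step makes ring A, places its three substituents correctly and closes the 21-membered ring, no ester has to be excised, and only demethylation would remain. On elegance and on the length of the endgame it is stronger than the chosen route. Against it, the known benzannulation is bimolecular and normally run with the alkyne in excess. Here the [2+2] step must close a macrocycle at high dilution, in competition with ketene dimerisation and intermolecular addition. The aryl ethynyl ether on a hindered, electron-rich phenol is laborious to make and thermally delicate, and both reactive termini must be carried on one chain. The macrocyclic variant has no close model, so the whole route would hang on an untested step with no way round it. The chosen route offers a ring A formation that is an intramolecular six-membered closure independent of dilution, and a macrocyclisation between two robust functional groups.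

Alternative 3: Ring B is disconnected by a Moore rearrangement to the racemic 4-alkenyl-4-hydroxycyclobutenone A7, assembled from squaric acid chemistry with the aryloxy group and the chain already attached. In the forward key step, heating A7 opens it to a hydroxy-dienylketene; 6π closure of the ketene carbon onto the terminal alkene carbon and tautomerisation give hydroquinone A6 with all four substituents placed. In its favour, the contiguous pattern of ring B arises by construction, and the diaryl ether is made early by addition–elimination on a squarate, without copper and before any macrocycle exists; on that point it is stronger than the chosen route. Against it, the pattern it builds can be bought in aldehyde 1, so the effort answers a question the target does not pose. A6 is a free hydroquinone that must be reprotected at once. The macrocycle then has to be closed by an sp3–sp2 carbon–carbon coupling between the chain terminus and the ring A bromide at high dilution, where β-hydride elimination and protodehalogenation compete, after silyl ether removal and activation of the chain end. This makes it longer than the chosen route and places the ring closure in a less reliable bond type. The chosen route takes ring B from the catalogue and closes the macrocycle through a carbon–oxygen bond.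

Key step: step 11

Remark: alkene 10 is drawn as its Z isomer; the Wittig step should give an E/Z mixture that is carried on unseparated, because step 7 removes the double bond.
Remark: the route is written from the bulk diacid 3; where diol 4 or bromo acid 7 is bought, steps 2 to 4 fall away.

## Route

Step 1
Reactants: 1 3-bromo-2-hydroxy-5-methoxybenzaldehyde
Product: 2 3-bromo-2,5-dimethoxybenzaldehyde
Conditions: MeI, K2CO3, DMF, 25 °C
Reagents that add atoms: iodomethane, CI
Why: Williamson O-methylation of the phenoxide; the methyl ether keeps ring B free of acidic protons through the ylide, dianion and copper steps.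

Step 2
Reactants: 3 tetradecanedioic acid
Product: 4 tetradecane-1,14-diol
Conditions: BH3·THF (3 equiv), THF, 0 °C to 65 °C; H2O
Reagents that add atoms: none
Why: Borane reduction of carboxylic acids to primary alcohols; both ends are identical and no other functional group is present.

Step 3
Reactants: 4 tetradecane-1,14-diol
Product: 5 14-bromotetradecan-1-ol
Conditions: 48% aq. HBr (1.1 equiv), toluene, reflux
Reagents that add atoms: hydrogen bromide, Br
Why: Two-phase monobromination of a symmetrical diol by SN2 on the protonated alcohol; the lipophilic bromo alcohol is withdrawn into toluene and away from the acid, so the second substitution is slow, and diol and dibromide are easily separated.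

Step 4
Reactants: 5 14-bromotetradecan-1-ol
Product: 7 14-bromotetradecanoic acid, via aldehyde 6 (not isolated)
Conditions: TEMPO (20 mol %), PhI(OAc)2 (2.5 equiv), MeCN/CH2Cl2/H2O, 25 °C
Reagents that add atoms: water, O
Why: Oxoammonium-mediated oxidation of a primary alcohol to the aldehyde, whose hydrate is oxidised on to the acid; a primary alkyl bromide is inert to these conditions.

Step 5
Reactants: 7 14-bromotetradecanoic acid
Product: 8 (13-carboxytridecyl)triphenylphosphonium bromide
Conditions: PPh3, MeCN, reflux
Reagents that add atoms: triphenylphosphine, c1ccc(cc1)P(c1ccccc1)c1ccccc1
Why: SN2 quaternisation of the phosphine by a primary bromide; the free carboxylic acid is tolerated.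

Step 6
Reactants: 8 (13-carboxytridecyl)triphenylphosphonium bromide, 2 3-bromo-2,5-dimethoxybenzaldehyde
Product: 10 (Z)-15-(3-bromo-2,5-dimethoxyphenyl)pentadec-14-enoic acid, via ylide 9 (not isolated)
Conditions: 8, NaN(SiMe3)2 (2 equiv), THF, 0 °C; then 2, −78 °C to 25 °C; aq. HCl
Reagents that add atoms: none
Why: Wittig olefination with a non-stabilised ylide formed beside the carboxylate by two equivalents of base; the aldehyde has no α-hydrogen, and the alkene geometry (Z expected to predominate) is of no consequence.

Step 7
Reactants: 10 (Z)-15-(3-bromo-2,5-dimethoxyphenyl)pentadec-14-enoic acid
Product: 11 15-(3-bromo-2,5-dimethoxyphenyl)pentadecanoic acid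
Conditions: TsNHNH2, NaOAc, DME/H2O, reflux; aq. HCl
Reagents that add atoms: none
Why: Diimide reduction, a concerted syn transfer of two hydrogens to the C=C bond; unlike hydrogenation over palladium it cannot cleave the aryl bromide needed in step 12.

Step 8
Reactants: 11 15-(3-bromo-2,5-dimethoxyphenyl)pentadecanoic acid
Product: 12 15-(3-bromo-2,5-dimethoxyphenyl)-1-(1H-imidazol-1-yl)pentadecan-1-one
Conditions: CDI (1.1 equiv), THF, 25 °C; cold aqueous wash to remove imidazole
Reagents that add atoms: 1,1'-carbonyldiimidazole, O=C(n1ccnc1)n1ccnc1
Why: Activation of the acid as its acyl imidazolide with loss of CO2; this acyl donor is reactive enough for a carbanion but carries no acidic or chloride-derived by-product into the dianion step.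

Step 9
Reactants: 13 2,2,6-trimethyl-4H-1,3-dioxin-4-one
Product: 15 2,2-dimethyl-6-(2-oxopropyl)-4H-1,3-dioxin-4-one, via lithium dienolate 14 (not isolated)
Conditions: 13 (2 equiv), LiN(SiMe3)2 (2 equiv), THF, −78 °C; AcCl (1 equiv), −78 °C; aq. NH4Cl
Reagents that add atoms: acetyl chloride, CC(=O)Cl
Why: Vinylogous Claisen acylation: deprotonation of the 6-methyl group gives the dienolate, which is acylated at the exocyclic carbon; the second equivalent of enolate serves as base for the more acidic product and is recovered as 13.

Step 10
Reactants: 15 2,2-dimethyl-6-(2-oxopropyl)-4H-1,3-dioxin-4-one, 12 15-(3-bromo-2,5-dimethoxyphenyl)-1-(1H-imidazol-1-yl)pentadecan-1-one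
Product: 17 6-[18-(3-bromo-2,5-dimethoxyphenyl)-2,4-dioxooctadecyl]-2,2-dimethyl-4H-1,3-dioxin-4-one, via dilithium dianion 16 (not isolated)
Conditions: 15 (2.2 equiv), LiN(iPr)2 (4.4 equiv), THF, −78 °C; then 12, −78 °C to −30 °C; aq. HCl to pH 3
Reagents that add atoms: none
Why: Claisen-type C-acylation of a 1,3-dianion: the terminal carbanion, formed last and least stabilised, is the nucleophilic site and attacks the acyl imidazolide; the excess of dianion takes up the acidic proton of the new 1,3-diketone.

Step 11
Reactants: 17 6-[18-(3-bromo-2,5-dimethoxyphenyl)-2,4-dioxooctadecyl]-2,2-dimethyl-4H-1,3-dioxin-4-one, 18 methanol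
Product: 22 methyl 2-[14-(3-bromo-2,5-dimethoxyphenyl)tetradecyl]-4,6-dihydroxybenzoate, via acylketene 19 (not isolated), via trioxo ester 20 (not isolated), via aldol carbinol 21 (not isolated)
Conditions: 18 (large excess), PhMe, 110 °C, sealed tube; then Cs2CO3 (2 equiv), MeOH, 25 °C; then HCl in MeOH, 25 °C
Reagents that add atoms: none
Why: At about 110 °C the dioxinone ring of 17 undergoes a retro-[4+2] fragmentation that expels acetone and leaves acylketene 19, and methanol 18, present in large excess, adds to the ketene carbon to give the 3,5,7-trioxo ester 20. Cs2CO3 then equilibrates the enolates of 20, and the carbanion at C2, between the ester and the C3 ketone, adds to the C7 ketone in a 6-(enolendo)-exo-trig aldol closure that forms the C2–C7 bond and carbinol 21. Loss of water from 21 (E1cB, completed by the HCl treatment) and enolisation of the two remaining ketones give the aromatic ring A of 22, and aromatisation makes the sequence irreversible. The closest known reaction type is the biomimetic resorcylate synthesis in which a diketo-dioxinone is thermolysed, the ketene is trapped by an alcohol and the chain is aromatised by aldol condensation. The two stereocentres of 21 are transient and are erased on aromatisation, so no stereocontrol is needed. The selectivity required is that of the cyclisation mode: the aldol closure of C2 on C7 must win over Claisen closure of C6 on the ester carbon, which would give an acylphloroglucinol, and over lactonisation to a 4-hydroxy-2-pyranone. The substrate secures this because a methyl ester is a far poorer electrophile than the C7 ketone toward a carbonate-generated enolate, because the more acidic C4 enolate has no six-membered closure open to it, and because the excess of 18 captures the ketene before an enol oxygen of the same chain can.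

Step 12
Reactants: 22 methyl 2-[14-(3-bromo-2,5-dimethoxyphenyl)tetradecyl]-4,6-dihydroxybenzoate
Product: 23 macrocyclic ester: methyl 2-hydroxybenzoate of ring A whose C4 oxygen is bonded to C3 of the 2,5-dimethoxy ring B and whose C6 is joined to C1 of ring B by the (CH2)14 chain
Conditions: CuI (30 mol %), N,N-dimethylglycine·HCl (60 mol %), Cs2CO3 (3 equiv), dioxane, 100 °C, syringe-pump addition of 22 to a final 2 mM
Reagents that add atoms: none
Why: Copper-catalysed Ullmann diaryl ether coupling run as a macrocyclisation: the phenoxide para to the ester, the more acidic and unchelated of the two, binds monovalent copper, which then inserts into the C–Br bond next to a methoxy group, a substitution pattern this coupling tolerates. Slow addition keeps the open-chain bromide dilute so that the 21-membered closure can compete with oligomerisation, and arylation of the other phenol would converge on 25 after step 13.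

Step 13
Reactants: 23 macrocyclic ester
Product: 25 ring B dimethyl ether of the target, via carboxylic acid 24 (not isolated)
Conditions: KOH (10 equiv), DMSO/H2O 4:1, 120 °C; then 6 M HCl to pH 1, 100 °C
Reagents that add atoms: none
Why: Saponification of the hindered, hydrogen-bonded salicylate needs forcing hydroxide, and the resulting acid 24 loses CO2 by ipso protonation, which the ortho hydroxyl and the para aryloxy group both favour; diaryl and methyl ethers are stable to both stages.

Step 14
Reactants: 25 ring B dimethyl ether of the target
Product: 26 target macrocycle CNP0393720.0
Conditions: BBr3 (5 equiv), CH2Cl2, −78 °C to 25 °C; degassed H2O, aq. Na2S2O4 wash, work-up under argon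
Reagents that add atoms: none
Why: Lewis-acid cleavage of aryl methyl ethers by bromide attack on the methyl group of the boron–ether adduct; the diaryl ether has no carbon open to SN2 and survives, and the reducing work-up protects the new hydroquinone from air oxidation.

## Compound list

1 | 3-bromo-2-hydroxy-5-methoxybenzaldehyde | COc1cc(Br)c(O)c(C=O)c1 | starting material
2 | 3-bromo-2,5-dimethoxybenzaldehyde | COc1cc(Br)c(OC)c(C=O)c1 | intermediate
3 | tetradecanedioic acid | OC(=O)CCCCCCCCCCCCC(=O)O | starting material
4 | tetradecane-1,14-diol | OCCCCCCCCCCCCCCO | intermediate
5 | 14-bromotetradecan-1-ol | OCCCCCCCCCCCCCCBr | intermediate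
6 | 14-bromotetradecanal | O=CCCCCCCCCCCCCCBr | intermediate
7 | 14-bromotetradecanoic acid | OC(=O)CCCCCCCCCCCCCBr | intermediate
8 | (13-carboxytridecyl)triphenylphosphonium bromide | OC(=O)CCCCCCCCCCCCC[P+](c1ccccc1)(c1ccccc1)c1ccccc1.[Br-] | intermediate
9 | sodium 14-(triphenylphosphoranylidene)tetradecanoate (carboxylate ylide) | [Na+].[O-]C(=O)CCCCCCCCCCCCC=P(c1ccccc1)(c1ccccc1)c1ccccc1 | intermediate
10 | (Z)-15-(3-bromo-2,5-dimethoxyphenyl)pentadec-14-enoic acid (E isomer carried along) | OC(=O)CCCCCCCCCCCC/C=C\c1cc(OC)cc(Br)c1OC | intermediate
11 | 15-(3-bromo-2,5-dimethoxyphenyl)pentadecanoic acid | OC(=O)CCCCCCCCCCCCCCc1cc(OC)cc(Br)c1OC | intermediate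
12 | 15-(3-bromo-2,5-dimethoxyphenyl)-1-(1H-imidazol-1-yl)pentadecan-1-one | O=C(CCCCCCCCCCCCCCc1cc(OC)cc(Br)c1OC)n1ccnc1 | intermediate
13 | 2,2,6-trimethyl-4H-1,3-dioxin-4-one | CC1=CC(=O)OC(C)(C)O1 | starting material
14 | lithium dienolate of 13 (lithium 2,2-dimethyl-6-methylidene-6H-1,3-dioxin-4-olate) | [Li+].[O-]C1=CC(=C)OC(C)(C)O1 | intermediate
15 | 2,2-dimethyl-6-(2-oxopropyl)-4H-1,3-dioxin-4-one | CC(=O)CC1=CC(=O)OC(C)(C)O1 | intermediate
16 | dilithium 1,3-dianion of 15 (drawn as enolate and terminal carbanion) | [Li+].[Li+].[CH2-]C([O-])=CC1=CC(=O)OC(C)(C)O1 | intermediate
17 | 6-[18-(3-bromo-2,5-dimethoxyphenyl)-2,4-dioxooctadecyl]-2,2-dimethyl-4H-1,3-dioxin-4-one | CC1(C)OC(=O)C=C(CC(=O)CC(=O)CCCCCCCCCCCCCCc2cc(OC)cc(Br)c2OC)O1 | intermediate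
18 | methanol | CO | starting material
19 | acylketene, 21-(3-bromo-2,5-dimethoxyphenyl)-3,5,7-trioxohenicos-1-en-1-one | O=C=CC(=O)CC(=O)CC(=O)CCCCCCCCCCCCCCc1cc(OC)cc(Br)c1OC | intermediate
20 | methyl 21-(3-bromo-2,5-dimethoxyphenyl)-3,5,7-trioxohenicosanoate | COC(=O)CC(=O)CC(=O)CC(=O)CCCCCCCCCCCCCCc1cc(OC)cc(Br)c1OC | intermediate
21 | methyl 2-[14-(3-bromo-2,5-dimethoxyphenyl)tetradecyl]-2-hydroxy-4,6-dioxocyclohexane-1-carboxylate (transient, configuration undefined) | COC(=O)C1C(=O)CC(=O)CC1(O)CCCCCCCCCCCCCCc1cc(OC)cc(Br)c1OC | intermediate
22 | methyl 2-[14-(3-bromo-2,5-dimethoxyphenyl)tetradecyl]-4,6-dihydroxybenzoate | COC(=O)c1c(O)cc(O)cc1CCCCCCCCCCCCCCc1cc(OC)cc(Br)c1OC | intermediate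
23 | macrocyclic ester: 21-membered diaryl ether, ring A methyl 2-hydroxybenzoate with C4–O–C3 link to 2,5-dimethoxy ring B and (CH2)14 chain from C6 of ring A to C1 of ring B | COC(=O)c1c(O)cc2cc1CCCCCCCCCCCCCCc1cc(OC)cc(O2)c1OC | intermediate
24 | macrocyclic carboxylic acid corresponding to 23 | OC(=O)c1c(O)cc2cc1CCCCCCCCCCCCCCc1cc(OC)cc(O2)c1OC | intermediate
25 | ring B dimethyl ether of the target macrocycle | Oc1cc2cc(c1)Oc1cc(OC)cc(c1OC)CCCCCCCCCCCCCC2 | intermediate
26 | target CNP0393720.0: 21-membered macrocycle of a 5-alkylresorcinol mono-aryl ether and a 2-aryloxy-6-alkylhydroquinone bridged by (CH2)14 | Oc1cc2cc(c1)Oc1cc(O)cc(c1O)CCCCCCCCCCCCCC2 | target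

## Step count and least certain steps

Total step count: 14. Longest linear sequence: 12 steps (from 3 through steps 2 to 8 and 10 to 14).

Step 11 (key step). What may go wrong: capture of the ketene by an enol oxygen of its own chain, giving a pyranone, if the methanol concentration falls; closure in the Claisen mode; or stalling at the carbinol stage without dehydration. The cause is that 19 and 20 have several nucleophilic and electrophilic sites within reach of one another. Fallback, from 17 back to 22: the aromatisation is run without thermolysis. Triethylamine in CH2Cl2 at 25 °C makes C5 of the intact dioxinone ring the aldol donor toward the terminal ketone, and dehydration gives 5-[14-(3-bromo-2,5-dimethoxyphenyl)tetradecyl]-7-hydroxy-2,2-dimethyl-4H-1,3-benzodioxin-4-one F1, in which no free ketene or triketone ever exists. NaOMe in methanol then opens F1 to 22, where the route resumes.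

Step 12. What may go wrong: intermolecular coupling to dimers and oligomers, slow insertion of copper into an electron-rich ortho-substituted C–Br bond, protodebromination, and low nucleophilicity of a phenoxide para to an ester. The cause is that a 21-membered closure has a low effective molarity and must run at 100 °C with a weak nucleophile. Fallback, from 22 back to 23: the polarity of the coupling is changed. Miyaura borylation (B2pin2, PdCl2(dppf), KOAc, dioxane, 80 °C) gives the pinacol boronate methyl 2-[14-[2,5-dimethoxy-3-(4,4,5,5-tetramethyl-1,3,2-dioxaborolan-2-yl)phenyl]tetradecyl]-4,6-dihydroxybenzoate F2. NaIO4 and NH4OAc in aqueous acetone free the boronic acid [3-[14-(3,5-dihydroxy-2-methoxycarbonylphenyl)tetradecyl]-2,5-dimethoxyphenyl]boronic acid F3. An oxidative Chan–Lam coupling (Cu(OAc)2, pyridine, 4 Å sieves, air, CH2Cl2, 25 °C, high dilution) then closes the ether at room temperature to 23.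

Step 10. What may go wrong: proton transfer from the newly formed 1,3-diketone to unreacted dianion, O-acylation, and attack of the dianion on the dioxinone carbonyl of another molecule. The cause is that the product is more acidic than the nucleophile's conjugate acid and the dianion is strongly basic. Fallback, from 12 back to 17: acylation is replaced by aldol addition and oxidation, which keeps the acidic diketone out of the anion chemistry. iBu2AlH at −78 °C reduces the imidazolide to 15-(3-bromo-2,5-dimethoxyphenyl)pentadecanal F4. Dianion 16 adds to F4 to give racemic 6-[18-(3-bromo-2,5-dimethoxyphenyl)-4-hydroxy-2-oxooctadecyl]-2,2-dimethyl-4H-1,3-dioxin-4-one F5. Dess–Martin periodinane oxidises F5 to 17.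

Step 13. What may go wrong: incomplete hydrolysis of the hindered, hydrogen-bonded ester and sluggish loss of CO2, because only one free hydroxyl activates the ipso position once the para oxygen is arylated. Fallback, from 22 back to 25: the order of the ring-forming and ester-removing steps is inverted. NaOH in aqueous methanol at reflux hydrolyses and decarboxylates the free 2,4-dihydroxybenzoate, which loses CO2 far more readily than 24, to give 5-[14-(3-bromo-2,5-dimethoxyphenyl)tetradecyl]benzene-1,3-diol F6. The Ullmann closure of step 12, applied to F6, whose two hydroxyls are equivalent, then gives 25 directly.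

## Further compounds

F1 | step 11 | 5-[14-(3-bromo-2,5-dimethoxyphenyl)tetradecyl]-7-hydroxy-2,2-dimethyl-4H-1,3-benzodioxin-4-one | CC1(C)OC(=O)c2c(CCCCCCCCCCCCCCc3cc(OC)cc(Br)c3OC)cc(O)cc2O1
F2 | step 12 | methyl 2-[14-[2,5-dimethoxy-3-(4,4,5,5-tetramethyl-1,3,2-dioxaborolan-2-yl)phenyl]tetradecyl]-4,6-dihydroxybenzoate | COC(=O)c1c(O)cc(O)cc1CCCCCCCCCCCCCCc1cc(OC)cc(B2OC(C)(C)C(C)(C)O2)c1OC
F3 | step 12 | [3-[14-(3,5-dihydroxy-2-methoxycarbonylphenyl)tetradecyl]-2,5-dimethoxyphenyl]boronic acid | COC(=O)c1c(O)cc(O)cc1CCCCCCCCCCCCCCc1cc(OC)cc(B(O)O)c1OC
F4 | step 10 | 15-(3-bromo-2,5-dimethoxyphenyl)pentadecanal | O=CCCCCCCCCCCCCCCc1cc(OC)cc(Br)c1OC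
F5 | step 10 | 6-[18-(3-bromo-2,5-dimethoxyphenyl)-4-hydroxy-2-oxooctadecyl]-2,2-dimethyl-4H-1,3-dioxin-4-one (racemic) | CC1(C)OC(=O)C=C(CC(=O)CC(O)CCCCCCCCCCCCCCc2cc(OC)cc(Br)c2OC)O1
F6 | step 13 | 5-[14-(3-bromo-2,5-dimethoxyphenyl)tetradecyl]benzene-1,3-diol | Oc1cc(O)cc(CCCCCCCCCCCCCCc2cc(OC)cc(Br)c2OC)c1
A1 | alternative 1 | Z,Z macrocyclic diene, ring A methyl ether and ring B dimethyl ether with a 1,13-diene bridge | COc1cc(/C=C\CCCCCCCCCC/C=C\c2cc(OC)cc3c2OC)cc(O3)c1
A2 | alternative 1 | 3-(3-formyl-5-methoxyphenoxy)-2,5-dimethoxybenzaldehyde | COc1cc(C=O)cc(Oc2cc(OC)cc(C=O)c2OC)c1
A3 | alternative 1 | dodecane-1,12-diylbis(triphenylphosphonium) dibromide | [Br-].[Br-].c1ccc(cc1)[P+](c1ccccc1)(c1ccccc1)CCCCCCCCCCCC[P+](c1ccccc1)(c1ccccc1)c1ccccc1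
A4 | alternative 2 | ring B dimethyl ether of the target (same structure as 25) | Oc1cc2cc(c1)Oc1cc(OC)cc(c1OC)CCCCCCCCCCCCCC2
A5 | alternative 2 | 3-[14-(3-ethynyloxy-2,5-dimethoxyphenyl)tetradecyl]cyclobut-2-en-1-one | O=C1C=C(CCCCCCCCCCCCCCc2cc(OC)cc(OC#C)c2OC)C1
A6 | alternative 3 | 2-(3-bromo-5-methoxyphenoxy)-6-[14-(tert-butyldimethylsilyloxy)tetradecyl]benzene-1,4-diol | Oc1cc(CCCCCCCCCCCCCCO[Si](C)(C)C(C)(C)C)c(O)c(Oc2cc(OC)cc(Br)c2)c1
A7 | alternative 3 | 3-(3-bromo-5-methoxyphenoxy)-4-[16-(tert-butyldimethylsilyloxy)hexadec-1-en-2-yl]-4-hydroxycyclobut-2-en-1-one (racemic) | O=C1C=C(Oc2cc(OC)cc(Br)c2)C1(O)C(=C)CCCCCCCCCCCCCCO[Si](C)(C)C(C)(C)C
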